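## The problem

The target (14) is a 2-methoxy-1,4-benzoquinone that carries at ring carbon C6 an unbranched fifteen-carbon chain, C1' to C15', whose only functional group is the acetoxy group on C2'. There is one ring and no ring fusion, so the task is to join the chain to an arene of the right oxygenation pattern and to set the single stereocentre C2' as R; since C2' is homobenzylic and isolated, with no other stereocentre to steer it, its configuration must come from a catalyst or a reagent. The quinone is the fragile part: it does not tolerate nucleophiles, bases, hydride or hydrogenation, and the C1' methylene is vinylogously acidic, so base can expel the C2' acetate. It should therefore be unveiled last, near neutral pH, from an arene that survives everything before. The acetate must be in place before that oxidation and must neither hydrolyse nor migrate to a neighbouring phenol oxygen. The ring pattern (C1 carbonyl flanked by the C2 methoxy group and the C6 chain, second carbonyl at C4) corresponds to a 2-methoxy-6-alkylphenol with a free para position, and commercial 2-bromo-6-methoxyphenol (1) has that pattern, with bromine marking the carbon that will bear the chain. The feature that opens the key step is the sequence arene–C1'H2–C2'H(O)–C3'H2: C2' is the carbinol carbon of a 2-arylethanol, and C3' can arrive as the terminus of an allyl group whose alkene later serves to attach C5' to C15'. The direct way to form C2'–C3', addition to the arylacetaldehyde 8, is compromised because that aldehyde enolises and self-condenses easily, so the bond should be made without ever handling 8 and without generating it anywhere outside the step that consumes it.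

## Retrosynthesis

14 to 13. The C4=O bond of the quinone is removed, which leads to (R)-1-(2-hydroxy-3-methoxyphenyl)pentadecan-2-yl acetate (13). The neighbouring choice, a protected hydroquinone carried through the route, would cost an extra oxygen on the starting arene and an oxidative deprotection that must spare the C2 methoxy group. Phenol 13 is robust and has both ortho positions occupied. The forward step must oxidise only the para carbon under conditions that leave the acetate alone.

13 to 12. No skeletal bond is cut; the O–benzyl bond and the C4'=C5' unsaturation are restored, giving (R,E)-1-[2-(benzyloxy)-3-methoxyphenyl]pentadec-4-en-2-yl acetate (12). A benzyl ether is preferred to a silyl or methyl ether because one neutral hydrogenation removes it and saturates the chain in the same operation. The forward step must not hydrogenolyse the acetate, which is safe because C2' is homobenzylic and not benzylic.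

12 to 10 and 11. The C4'=C5' double bond is cut by cross-metathesis into the homoallylic acetate 10 and 1-dodecene (11). A cut at C2'–C3' with a long-chain nucleophile would need aldehyde 8 free and an enantioselective alkyl addition; a cut at C3'–C4' would need an sp3 electrophile beta to the oxygenated stereocentre. Metathesis uses a commodity alkene and reduces the chiral fragment to five chain carbons. The forward reaction must keep the chain length exact, so double-bond migration has to be suppressed.

10 to 9. The acyl C–O bond is cut, giving the homoallylic alcohol 9. Acetylation is placed here, not after hydrogenolysis, because at this stage there is no competing phenol, and because the free hydroxyl is then masked before metathesis. The forward step is a routine acylation that does not touch the C2'–O bond.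

9 to 6 and 7. The C2'–C3' bond is cut, giving 2-[2-(benzyloxy)-3-methoxyphenyl]ethanol (6) and allyl acetate (7). A chiral allylmetal reagent would also make this bond, but only from isolated aldehyde 8. A cut at C1'–C2' would need a benzylic nucleophile and a chiral electrophile made separately. Coupling at the alcohol oxidation level starts from a stable achiral alcohol and a commodity ester, and removes the only stereocentre from the precursor. The forward reaction must control the aldehyde face through the catalyst alone and must not let 8 accumulate.

6 to 3 and 4. The bond from the ring to C1' is cut, giving 2-(benzyloxy)-1-bromo-3-methoxybenzene (3), used as its Grignard reagent 5, and ethylene oxide (4). The neighbouring choice, oxidative cleavage of an allyl side chain followed by reduction, would release aldehyde 8 in the flask, which is the species the plan is built to avoid. The epoxide opening brings in C1' and C2' already at the alcohol oxidation level and leaves a precursor with no side chain at all. The forward step must transfer the aryl group to the epoxide faster than halide opens it, which is the task of the copper catalyst.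

3 to 1 and 2. The O–CH2Ph bond is cut, giving 2-bromo-6-methoxyphenol (1) and benzyl bromide (2). Both are commercial, the phenol must be masked before the organomagnesium step in any case, and the forward reaction is a plain phenol alkylation.

## Roads not taken

Alternative 1: The cut goes through the benzene ring itself. Three ring bonds (phenol C1–C2, C3–C4 and C1–C6) are taken apart, leading to the 3-substituted cyclobutenone A2 and methoxyacetylene A3. In the forward sense (Danheiser benzannulation), heating opens A2 by 4π electrocyclic ring opening to a vinylketene, which adds A3 in a [2+2] cycloaddition. The new cyclobutenone opens again, the dienylketene closes by 6π electrocyclisation and tautomerises to phenol A1. Oxidation of A1 at the carbon between the methoxy group and the chain would give 14.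
- Merits: the substitution pattern follows from the mechanism, no phenol protecting group is needed, the acetate rides through, and A1 is one step from 14.
- Weak points: the key step spends three bond formations on a ring that can be bought, and it does nothing for C2'. The stereocentre must already be present in A2, in practice in the homopropargylic acetate A4, from which A2 would come by cycloaddition of a halogenated ketene and reductive dehalogenation. A3 is volatile and of limited stability. A1 is a 3,5-disubstituted phenol whose para carbon is flanked on both sides while both ortho carbons are open, so the closing oxidation is more hindered and less clearly para-selective than that of 13.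
- Comparison: this road is better in protecting-group economy, with no benzyl group and no hydrogenation. The chosen plan sets against this a key step that creates the stereocentre instead of presupposing it, commodity sources for all carbon atoms, and a final phenol with only the para position free.

Alternative 2: The cut is at C2'–O, traced back to a C2'–B bond formed together with C1'–H across the double bond of the E-styrene A6. In the forward sense a copper boryl species carrying a chiral N-heterocyclic carbene, generated from CuCl, NaOtBu and the diboron reagent A7, adds across C1'=C2' with copper at the benzylic carbon and boron at C2'. An alcohol protonates the C1'–Cu bond and gives boronate A5. Stereoretentive oxidation of the C–B bond, acetylation and hydrogenolysis would lead to A1, which is oxidised as in alternative 1.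
- Merits: the whole fifteen-carbon chain is in place before the stereocentre is set, so no chain-length question arises. In this respect the road is better than the chosen plan, whose metathesis must be guarded against double-bond migration. The regiochemistry is enforced by the benzylic copper intermediate and the stereocentre is catalyst-controlled.
- Weak points: A6 must be geometrically pure, since the two alkene isomers would not give the same enantiomer with the same selectivity. Its 3-benzyloxy-5-methoxy arene requires differentiation of two equivalent meta oxygens of a symmetric precursor, followed by an E-selective olefination. Boron is only a placeholder for oxygen and costs an extra oxidation step. The end game shares the hindered para oxidation of A1.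
- Comparison: the sequence would be two to three steps longer. The chosen plan sets against its metathesis risk a commercial arene with the correct pattern, creation of the carbinol stereocentre with its oxygen already in place, and the unambiguous final oxidation of 13.

Alternative 3: The cut is at C1'–C2', giving the benzylzinc bromide A10 and racemic 1-bromotetradecyl acetate A9. In the forward sense, under NiBr2(glyme) and a chiral bis(oxazoline), halogen abstraction from either enantiomer of A9 gives the same α-acetoxyalkyl radical. The chiral benzylnickel species captures it, and reductive elimination forms C1'–C2' and sets C2', giving A8. Hydrogenolysis of A8 gives 13 and oxidation gives 14.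
- Merits: this is the most convergent road. The acetate is already present, the chain is complete, there is no metathesis, and it ends in the same favourable phenol 13. In steps after the key step (two against four) and in security of chain length it is better than the chosen plan.
- Weak points: this class of enantioconvergent coupling is established mainly for unactivated alkylzinc reagents. An ortho-disubstituted benzylic zinc reagent transmetalates differently and homocouples readily, and the enantioselectivity would have to be established anew for it. A9 is a moisture-sensitive α-halo ester that must be prepared fresh, and both partners are air-sensitive. A10 needs several steps from a commercial benzaldehyde (protection, reduction, bromination, zinc insertion), so the overall count is not lower.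
- Comparison: if the coupling proved general for A10, this road would be shorter after the key step and more convergent. The chosen plan sets against that a key step whose substrate, an unbranched primary alcohol, lies at the centre of the documented scope of the reaction, bench-stable partners in that step, and routine steps around it.

Key step: step 3

Assumption on the sense of induction: the (R)-configured bisphosphine is taken to deliver the allyl group to the aldehyde face that gives (R)-9, by analogy with this catalyst family for primary alcohols whose carbinol substituent outranks allyl. The configuration of 9 would be checked by Mosher ester analysis, and the ligand antipode used if the check demands it.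

Assumption on alkene geometry: 12 is expected as an E/Z mixture with E predominant and is drawn as E; the geometry is erased in step 6.

Step 1
Reactants: 1 2-bromo-6-methoxyphenol; 2 benzyl bromide
Product: 3 2-(benzyloxy)-1-bromo-3-methoxybenzene
Conditions: K2CO3, DMF, rt
Reagents that add atoms: none
Why: Williamson ether synthesis: the phenoxide formed with carbonate displaces bromide from the benzylic carbon by SN2, and the aryl bromide is inert to these conditions. The benzyl ether masks the acidic phenol before the organomagnesium step and is removed later by the same hydrogenation that saturates the chain.

Step 2
Reactants: 3 2-(benzyloxy)-1-bromo-3-methoxybenzene; 4 ethylene oxide (oxirane)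
Product: 6 2-[2-(benzyloxy)-3-methoxyphenyl]ethanol, via arylmagnesium bromide 5 (not isolated)
Conditions: Mg turnings, I2 (cat.), THF, 50 °C; then CuI (10 mol %), ethylene oxide (1.5 equiv, THF solution), −30 to 0 °C; then H2O
Reagents that add atoms: none
Why: Insertion of magnesium into the aryl C–Br bond gives the Grignard reagent, and copper-catalysed SN2 opening of the epoxide through an arylcuprate delivers C1' and C2' directly at the alcohol oxidation level, so no arylacetaldehyde is formed on the way. The benzyl and methyl ethers are inert to the organomagnesium reagent, and catalytic CuI at low temperature lets aryl transfer outrun opening of the epoxide by bromide.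

Step 3
Reactants: 6 2-[2-(benzyloxy)-3-methoxyphenyl]ethanol; 7 allyl acetate
Product: 9 (R)-1-[2-(benzyloxy)-3-methoxyphenyl]pent-4-en-2-ol, via arylacetaldehyde 8 (not isolated)
Conditions: [Ir(cod)Cl]2 (2.5 mol %), (R)-BINAP (5 mol %), 4-chloro-3-nitrobenzoic acid (10 mol %), Cs2CO3 (20 mol %), allyl acetate (excess), THF, 100 °C, sealed tube
Reagents that add atoms: none
Why: This is the iridium-catalysed transfer-hydrogenative carbonyl allylation from the alcohol oxidation level (Krische allylation), and the closest known reaction type is this same coupling of unbranched primary alcohols with allyl acetate. [Ir(cod)Cl]2, the bisphosphine, the nitrobenzoic acid and allyl acetate assemble an ortho-cyclometallated π-allyl C,O-benzoate complex of trivalent iridium; exchange of 6 onto the metal and β-hydride elimination give aldehyde 8 and an iridium hydride, which is deprotonated to a monovalent iridium species that ionises another molecule of allyl acetate and so returns to the π-allyl complex with loss of acetic acid. Aldehyde 8 is allylated through the σ-allyl form in a closed six-membered chair transition state with the arylmethyl group equatorial, and alkoxide exchange with fresh 6 releases 9 and starts the next dehydrogenation. No ring is closed; one C–C bond (C2'–C3') and one stereocentre (C2') are formed. C2' is set by catalyst control alone: the (R)-bisphosphine fixes the chirality at the octahedral iridium centre, which leaves one aldehyde face open to the allyl ligand, and the substrate has no stereocentre to reinforce or oppose it. The step needs enantiofacial selectivity, C-allylation in preference to O-allylation, and suppression of enolisation and aldol chemistry of 8; the first is secured by the ligand, the second by the benzyl protection of the phenol and the low tendency of aliphatic alkoxides to attack the allyl ligand of this complex, the third by the fact that 8 is generated only as fast as the allyliridium species consumes it. The secondary alcohol 9 is expected to resist further dehydrogenation because its homoallylic alkene occupies the coordination site that β-hydride elimination would need.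

Step 4
Reactants: 9 (R)-1-[2-(benzyloxy)-3-methoxyphenyl]pent-4-en-2-ol
Product: 10 (R)-1-[2-(benzyloxy)-3-methoxyphenyl]pent-4-en-2-yl acetate
Conditions: Ac2O, pyridine, DMAP (cat.), CH2Cl2, 0 °C to rt
Reagents that add atoms: acetic anhydride, CC(=O)OC(C)=O
Why: DMAP-catalysed O-acylation (nucleophilic acyl substitution) of an unhindered secondary alcohol; the C2'–O bond is not touched, so the configuration is retained. Acetylating now avoids competition from the phenol that appears later and masks the hydroxyl before metathesis.

Step 5
Reactants: 10 (R)-1-[2-(benzyloxy)-3-methoxyphenyl]pent-4-en-2-yl acetate; 11 1-dodecene
Product: 12 (R,E)-1-[2-(benzyloxy)-3-methoxyphenyl]pentadec-4-en-2-yl acetate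
Conditions: second-generation Grubbs catalyst RuCl2(=CHPh)(H2IMes)(PCy3) (5 mol %), 1-dodecene (4 equiv), 1,4-benzoquinone (10 mol %), CH2Cl2, 40 °C
Reagents that add atoms: none
Why: Olefin cross-metathesis of two unhindered terminal alkenes through ruthenium alkylidene and metallacyclobutane intermediates, driven by loss of ethene; the excess of the cheap partner should push 10 to the cross product, and the dodecene homodimer is removed as a hydrocarbon. The benzoquinone additive intercepts ruthenium hydrides that would otherwise move the double bond and blur the chain length; the E/Z ratio is of no consequence.

Step 6
Reactants: 12 (R,E)-1-[2-(benzyloxy)-3-methoxyphenyl]pentadec-4-en-2-yl acetate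
Product: 13 (R)-1-(2-hydroxy-3-methoxyphenyl)pentadecan-2-yl acetate
Conditions: H2 (1 atm), 10% Pd/C, EtOAc, rt
Reagents that add atoms: none
Why: Heterogeneous catalytic hydrogenation saturates the disubstituted alkene and hydrogenolyses the benzyl ether in one operation. The acetate sits on a homobenzylic carbon and should not be cleaved, and the neutral aprotic solvent gives no occasion for acyl migration to the new phenol.

Step 7
Reactants: 13 (R)-1-(2-hydroxy-3-methoxyphenyl)pentadecan-2-yl acetate
Product: 14 (R)-1-(5-methoxy-3,6-dioxocyclohexa-1,4-dien-1-yl)pentadecan-2-yl acetate
Conditions: (KSO3)2NO (2.5 equiv), KH2PO4 (aq), acetone/H2O, rt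
Reagents that add atoms: potassium nitrosodisulfonate (Fremy's salt), [K+].[K+].[O-]S(=O)(=O)N([O])S(=O)(=O)[O-]
Why: Teuber oxidation: one equivalent of the nitroxyl radical removes the phenolic hydrogen, a second couples at the free para carbon, and loss of imidodisulfonate leaves the para-quinone. Both ortho positions carry substituents, so only the para carbon is open; the buffered, near-neutral medium should spare the acetate, and the stereocentre is remote from the reacting ring.

## Compound list

1 | 2-bromo-6-methoxyphenol | COc1cccc(Br)c1O | starting material
2 | benzyl bromide | BrCc1ccccc1 | starting material
3 | 2-(benzyloxy)-1-bromo-3-methoxybenzene | COc1cccc(Br)c1OCc1ccccc1 | intermediate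
4 | ethylene oxide (oxirane) | C1CO1 | starting material
5 | [2-(benzyloxy)-3-methoxyphenyl]magnesium bromide (not isolated) | COc1cccc([Mg]Br)c1OCc1ccccc1 | intermediate
6 | 2-[2-(benzyloxy)-3-methoxyphenyl]ethanol | OCCc1cccc(OC)c1OCc1ccccc1 | intermediate
7 | allyl acetate | C=CCOC(C)=O | starting material
8 | 2-[2-(benzyloxy)-3-methoxyphenyl]acetaldehyde (not isolated) | O=CCc1cccc(OC)c1OCc1ccccc1 | intermediate
9 | (R)-1-[2-(benzyloxy)-3-methoxyphenyl]pent-4-en-2-ol | C=CC[C@H](Cc1cccc(OC)c1OCc1ccccc1)O | intermediate
10 | (R)-1-[2-(benzyloxy)-3-methoxyphenyl]pent-4-en-2-yl acetate | C=CC[C@H](Cc1cccc(OC)c1OCc1ccccc1)OC(C)=O | intermediate
11 | 1-dodecene | C=CCCCCCCCCCC | starting material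
12 | (R,E)-1-[2-(benzyloxy)-3-methoxyphenyl]pentadec-4-en-2-yl acetate (E drawn; E/Z mixture carried forward) | CCCCCCCCCC/C=C/C[C@H](Cc1cccc(OC)c1OCc1ccccc1)OC(C)=O | intermediate
13 | (R)-1-(2-hydroxy-3-methoxyphenyl)pentadecan-2-yl acetate | CCCCCCCCCCCCC[C@H](Cc1cccc(OC)c1O)OC(C)=O | intermediate
14 | (R)-1-(5-methoxy-3,6-dioxocyclohexa-1,4-dien-1-yl)pentadecan-2-yl acetate | CCCCCCCCCCCCC[C@H](CC1=CC(=O)C=C(OC)C1=O)OC(C)=O | target

## Step count and risk assessment

Total steps: 7. Longest linear sequence: 7 steps, from 1 to 14; compounds 2, 4, 7 and 11 are purchased and enter directly.

Step 3 (key step). The most likely failure is insufficient facial selectivity, because the ortho-benzyloxy oxygen could coordinate to iridium and disturb the chair transition state. A second possibility is loss of material through enolisation and aldol condensation of the transient aldehyde at 100 °C if allyl transfer is slow for this hindered arylethanol. The fallback buys the configuration from the chiral pool, forms no aldehyde, and sets out from the Grignard reagent 5, generated from 3 as in step 2.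
- Copper-catalysed opening (CuI cat., THF, −30 °C) of commercial (S)-epichlorohydrin at its unsubstituted epoxide carbon by 5 would give (S)-1-[2-(benzyloxy)-3-methoxyphenyl]-3-chloropropan-2-ol F1.
- Ring closure with NaOH in THF/H2O gives (S)-2-[2-(benzyloxy)-3-methoxybenzyl]oxirane F2; no bond to the stereocentre is broken in either operation.
- Opening of F2 at its terminal carbon with vinylmagnesium bromide and catalytic CuI in THF at −30 °C gives 9, where the route is rejoined.
- The price is two extra steps.

Step 5. The most likely failure is migration of the double bond by ruthenium hydride species before or after metathesis, which would give chain-shortened or chain-lengthened homologues that cannot be separated after hydrogenation. Self-metathesis of 10 could also hold back conversion. The fallback forms the C5'–C6' bond by sp3–sp3 coupling and sets out from 10.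
- Hydroboration of 10 with 9-BBN in THF gives (R)-5-(9-borabicyclo[3.3.1]nonan-9-yl)-1-[2-(benzyloxy)-3-methoxyphenyl]pentan-2-yl acetate F3, which is not isolated.
- Alkyl–alkyl Suzuki–Miyaura coupling of F3 with 1-bromodecane (Pd(OAc)2, PCy3, K3PO4·H2O, THF, rt) gives (R)-1-[2-(benzyloxy)-3-methoxyphenyl]pentadecan-2-yl acetate F4, the same structure as A8.
- Hydrogenolysis of F4 under the conditions of step 6 returns to the route at 13.
- The chain length is then fixed by the two coupling partners, and no alkene is present to migrate.

Step 7. The most likely failure is slow, incomplete oxidation because the lipophilic phenol dissolves poorly in the aqueous medium that the radical salt needs, while the salt decomposes; prolonged exposure could also start over-oxidation of the quinone. The fallback changes oxidant class and medium and sets out from 13. Phenol 13 is oxidised with O2 (1 atm) and catalytic Co(salen), N,N'-bis(salicylidene)ethylenediaminocobalt (divalent cobalt), in DMF at rt. A cobalt–dioxygen adduct generates the phenoxyl radical and delivers oxygen to the para carbon in a homogeneous organic solution, giving 14 directly. No new compound is involved.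

Step 2. The most likely failure is opening of ethylene oxide by bromide from the magnesium salts in competition with aryl transfer, which consumes the epoxide, together with sluggish initiation and biaryl coupling during formation of the Grignard reagent from the hindered, electron-rich bromide. The fallback builds the two-carbon arm from a vinyl group, uses no organomagnesium reagent, and sets out from 3.
- Suzuki–Miyaura coupling of 3 with potassium vinyltrifluoroborate CH2=CHBF3K (PdCl2(dppf), Cs2CO3, THF/H2O, 80 °C) gives 2-(benzyloxy)-1-ethenyl-3-methoxybenzene F5.
- Hydroboration of F5 with 9-BBN in THF places boron on the terminal carbon and gives 9-{2-[2-(benzyloxy)-3-methoxyphenyl]ethyl}-9-borabicyclo[3.3.1]nonane F6, which is not isolated.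
- Oxidation of F6 with NaOH/H2O2 returns to the route at 6; this path, too, forms no arylacetaldehyde.

Further compounds

F1 | step 3 | (S)-1-[2-(benzyloxy)-3-methoxyphenyl]-3-chloropropan-2-ol | ClC[C@@H](O)Cc1cccc(OC)c1OCc1ccccc1
F2 | step 3 | (S)-2-[2-(benzyloxy)-3-methoxybenzyl]oxirane | C1[C@H](Cc2cccc(OC)c2OCc2ccccc2)O1
F3 | step 5 | (R)-5-(9-borabicyclo[3.3.1]nonan-9-yl)-1-[2-(benzyloxy)-3-methoxyphenyl]pentan-2-yl acetate | B1(C2CCCC1CCC2)CCC[C@H](Cc1cccc(OC)c1OCc1ccccc1)OC(C)=O
F4 | step 5 | (R)-1-[2-(benzyloxy)-3-methoxyphenyl]pentadecan-2-yl acetate | CCCCCCCCCCCCC[C@H](Cc1cccc(OC)c1OCc1ccccc1)OC(C)=O
F0 | step 7 | none | none
F5 | step 2 | 2-(benzyloxy)-1-ethenyl-3-methoxybenzene | C=Cc1cccc(OC)c1OCc1ccccc1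
F6 | step 2 | 9-{2-[2-(benzyloxy)-3-methoxyphenyl]ethyl}-9-borabicyclo[3.3.1]nonane | B1(C2CCCC1CCC2)CCc1cccc(OC)c1OCc1ccccc1
A1 | alternative 1 | (R)-1-(3-hydroxy-5-methoxyphenyl)pentadecan-2-yl acetate | CCCCCCCCCCCCC[C@H](Cc1cc(O)cc(OC)c1)OC(C)=O
A2 | alternative 1 | (R)-1-(3-oxocyclobut-1-en-1-yl)pentadecan-2-yl acetate | CCCCCCCCCCCCC[C@H](CC1=CC(=O)C1)OC(C)=O
A3 | alternative 1 | methoxyacetylene | C#COC
A4 | alternative 1 | (R)-heptadec-1-yn-4-yl acetate | C#CC[C@@H](CCCCCCCCCCCCC)OC(C)=O
A5 | alternative 2 | (R)-2-{1-[3-(benzyloxy)-5-methoxyphenyl]pentadecan-2-yl}-4,4,5,5-tetramethyl-1,3,2-dioxaborolane | CCCCCCCCCCCCC[C@H](Cc1cc(OC)cc(OCc2ccccc2)c1)B1OC(C)(C)C(C)(C)O1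
A6 | alternative 2 | (E)-1-(benzyloxy)-3-methoxy-5-(pentadec-1-en-1-yl)benzene | CCCCCCCCCCCCC/C=C/c1cc(OC)cc(OCc2ccccc2)c1
A7 | alternative 2 | bis(pinacolato)diboron | CC1(C)OB(OC1(C)C)B1OC(C)(C)C(C)(C)O1
A8 | alternative 3 | (R)-1-[2-(benzyloxy)-3-methoxyphenyl]pentadecan-2-yl acetate | CCCCCCCCCCCCC[C@H](Cc1cccc(OC)c1OCc1ccccc1)OC(C)=O
A9 | alternative 3 | racemic 1-bromotetradecyl acetate | CCCCCCCCCCCCCC(Br)OC(C)=O
A10 | alternative 3 | [2-(benzyloxy)-3-methoxybenzyl]zinc bromide | Br[Zn]Cc1cccc(OC)c1OCc1ccccc1
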